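**Retrosynthetic overview**

1. The target is reached from a bicyclic C12 ketone (ring A as a 14‑acetoxycyclohexanone, ring B still carrying a C3–C4 alkyne) by tailoring only: Z‑semireduction, E1cB, enone epoxidation, ketone reduction, acetylation, desilylation.
2. The bicyclic ketone comes from a 14‑membered carbocycle, the cembranoid‑type seco form of the briarane skeleton. One transannular C1–C10 bond closes the six‑membered ring A (C1, C10–C14) and the ten‑membered ring B (C1–C10) together, as in the presumed cembrane‑to‑briarane biosynthesis.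
3. Enabling feature: C1 and C10 are the two fusion atoms shared by rings A and B. C1 is quaternary and bears methyl C15, so it can be made as a tertiary radical by hydrogen‑atom addition to a C1=C15 methylene. C10 lies β to the C12 oxygen, so with C12 as a ketone the C10=C11 bond is an enone acceptor.
4. The macrocycle comes from a Sonogashira ring closure (C4–C5) after a Nozaki–Hiyama–Kishi union (C9–C10) of a lactone aldehyde with an iodoenone that is itself made by an aldol (C13–C14).
5. The lactone (ring C, formed first) comes from Sharpless epoxidation and epoxy‑ester lactonization of a dienol built from a lactate‑derived phosphonosuccinate and a bromo enal. Ring order: lactone, 14‑membered ring, rings A and B in one step, epoxide last.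

Key step: step 22

Remark: briarane numbering (C1–C20) is used for all intermediates, and the C14 oxygen is a temporary leaving group. All six starting materials are taken as commercially available. The senses of induction quoted for ProPhenol, the tartrate and the sulfonamide ligand follow the usual models; the antipodal ligand would be used if a sense proved opposite.

**Route**

Step 1
Reactants: 1 2-methylenepropane-1,3-diol
Product: 2 2-(hydroxymethyl)prop-2-en-1-yl acetate
Conditions: vinyl acetate, lipase (Candida antarctica lipase B, immobilized), THF, rt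
Reagents that add atoms: vinyl acetate, CC(=O)OC=C
Why: Lipase‑catalysed transesterification with an enol ester is irreversible and should stop at the monoacetate of the symmetric diol (enzymatic monoacylation); no stereocenter is formed.

Step 2
Reactants: 2 2-(hydroxymethyl)prop-2-en-1-yl acetate
Product: 3 2-formylprop-2-en-1-yl acetate
Conditions: MnO2, CH2Cl2, rt
Reagents that add atoms: none
Why: Allylic oxidation with MnO2 should give the enal without touching the acetate.

Step 3
Reactants: 3 2-formylprop-2-en-1-yl acetate; 4 ethynyltrimethylsilane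
Product: 6 (3R)-3-hydroxy-2-methylidene-5-(trimethylsilyl)pent-4-yn-1-yl acetate, via alkynylzinc reagent 5 (not isolated)
Conditions: Me2Zn, (S,S)-ProPhenol (cat.), Ph3P=O (cat.), toluene, 0 °C
Reagents that add atoms: none
Why: Zinc–ProPhenol catalysed asymmetric alkynylation of an enal; the dinuclear zinc catalyst should direct alkynylzinc 5 to the Si face of the formyl group and so set the future C2 carbinol.

Step 4
Reactants: 6 (3R)-3-hydroxy-2-methylidene-5-(trimethylsilyl)pent-4-yn-1-yl acetate
Product: 7 (3R)-3-[(tert-butyldimethylsilyl)oxy]-2-methylidene-5-(trimethylsilyl)pent-4-yn-1-yl acetate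
Conditions: TBSCl, imidazole, DMF, rt
Reagents that add atoms: tert-butyldimethylsilyl chloride, CC(C)(C)[Si](C)(C)Cl
Why: Standard silylation of the secondary alcohol; the TBS ether is kept to the last step.

Step 5
Reactants: 7 (3R)-3-[(tert-butyldimethylsilyl)oxy]-2-methylidene-5-(trimethylsilyl)pent-4-yn-1-yl acetate
Product: 8 (3S)-3-[(tert-butyldimethylsilyl)oxy]-2-methylidenepent-4-yn-1-ol
Conditions: K2CO3 (cat.), MeOH, rt
Reagents that add atoms: none
Why: Methanolysis should remove the acetate and the alkynyl silyl group in one operation while the secondary TBS ether survives (the descriptor changes only because of CIP ranking).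

Step 6
Reactants: 8 (3S)-3-[(tert-butyldimethylsilyl)oxy]-2-methylidenepent-4-yn-1-ol
Product: 9 (3S)-3-[(tert-butyldimethylsilyl)oxy]-2-methylidenepent-4-ynal
Conditions: MnO2, CH2Cl2, rt
Reagents that add atoms: none
Why: Selective allylic oxidation with MnO2 gives the non‑enolizable enal that will supply C14.

Step 7
Reactants: 10 (E)-3-iodo-2-methylprop-2-enoic acid
Product: 11 (E)-3-iodo-N-methoxy-N,2-dimethylprop-2-enamide
Conditions: MeNH(OMe)·HCl, EDC·HCl, Et3N, CH2Cl2, 0 °C to rt
Reagents that add atoms: N,O-dimethylhydroxylamine hydrochloride, CNOC.Cl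
Why: Carbodiimide amide coupling gives the Weinreb amide with the alkene geometry unchanged.

Step 8
Reactants: 11 (E)-3-iodo-N-methoxy-N,2-dimethylprop-2-enamide
Product: 12 (E)-4-iodo-3-methylbut-3-en-2-one
Conditions: MeMgBr, THF, −20 °C
Reagents that add atoms: methylmagnesium bromide, C[Mg]Br
Why: Weinreb ketone synthesis; the chelated adduct prevents over‑addition and the Grignard reagent does not exchange with the vinyl iodide at this temperature.

Step 9
Reactants: 12 (E)-4-iodo-3-methylbut-3-en-2-one; 9 (3S)-3-[(tert-butyldimethylsilyl)oxy]-2-methylidenepent-4-ynal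
Product: 13 (1E,5R,7S)-7-[(tert-butyldimethylsilyl)oxy]-5-hydroxy-1-iodo-2-methyl-6-methylidenenon-1-en-8-yn-3-one
Conditions: (S,S)-ProPhenol (cat.), Et2Zn (cat.), Ph3P=S (cat.), 4 Å MS, THF, 0 °C
Reagents that add atoms: none
Why: Zinc–ProPhenol catalysed direct aldol addition of a methyl ketone; 12 can enolize only at its methyl group and 9 cannot enolize, and Re‑face attack should give the (R)-carbinol at C14, a temporary center removed in step 24.

Step 10
Reactants: 14 tert-butyl (R)-2-hydroxypropanoate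
Product: 15 tert-butyl (R)-2-{[(trifluoromethyl)sulfonyl]oxy}propanoate
Conditions: Tf2O, 2,6-lutidine, CH2Cl2, −78 °C
Reagents that add atoms: trifluoromethanesulfonic anhydride, O=S(=O)(OS(=O)(=O)C(F)(F)F)C(F)(F)F
Why: O‑Triflation proceeds with retention and provides the leaving group for the stereospecific alkylation.

Step 11
Reactants: 16 triethyl phosphonoacetate; 15 tert-butyl (R)-2-{[(trifluoromethyl)sulfonyl]oxy}propanoate
Product: 18 4-tert-butyl 1-ethyl (3S)-2-(diethoxyphosphoryl)-3-methylbutanedioate, via sodium phosphonoacetate 17 (not isolated)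
Conditions: NaH, THF, 0 °C; then 15, 0 °C to rt
Reagents that add atoms: none
Why: SN2 alkylation of the stabilized carbanion 17 by the lactate triflate with inversion sets the future C17 methyl center; the phosphonate carbon stays a mixture, which is irrelevant.

Step 12
Reactants: 19 4-[(tert-butyldimethylsilyl)oxy]but-2-yn-1-ol
Product: 21 (Z)-3-bromo-4-[(tert-butyldimethylsilyl)oxy]but-2-en-1-ol, via vinylalanate 20 (not isolated)
Conditions: NaAlH2(OCH2CH2OMe)2, THF, 0 °C; then NBS, −78 °C
Reagents that add atoms: N-bromosuccinimide, O=C1CCC(=O)N1Br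
Why: Hydroxyl‑directed trans‑hydroalumination of the propargylic alcohol places aluminum on the distal alkyne carbon (20), and bromination with retention gives the Z vinyl bromide with bromine cis to the carbinol carbon.

Step 13
Reactants: 21 (Z)-3-bromo-4-[(tert-butyldimethylsilyl)oxy]but-2-en-1-ol
Product: 22 (Z)-3-bromo-4-[(tert-butyldimethylsilyl)oxy]but-2-enal
Conditions: MnO2, CH2Cl2, rt
Reagents that add atoms: none
Why: Neutral allylic oxidation should give the β‑bromo enal without Z/E isomerization.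

Step 14
Reactants: 18 4-tert-butyl 1-ethyl (3S)-2-(diethoxyphosphoryl)-3-methylbutanedioate; 22 (Z)-3-bromo-4-[(tert-butyldimethylsilyl)oxy]but-2-enal
Product: 23 4-tert-butyl 1-ethyl (2E,3R)-2-{(2Z)-3-bromo-4-[(tert-butyldimethylsilyl)oxy]but-2-en-1-ylidene}-3-methylbutanedioate
Conditions: LiCl, iPr2NEt, MeCN, 0 °C to rt
Reagents that add atoms: none
Why: Horner–Wadsworth–Emmons olefination under LiCl/amine conditions should place the conjugated ester trans to the dienyl chain (E), and the weak base should leave the α‑methyl center and the β‑bromo enal intact.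

Step 15
Reactants: 23 4-tert-butyl 1-ethyl (2E,3R)-2-{(2Z)-3-bromo-4-[(tert-butyldimethylsilyl)oxy]but-2-en-1-ylidene}-3-methylbutanedioate
Product: 24 tert-butyl (2R,3E,5Z)-6-bromo-7-[(tert-butyldimethylsilyl)oxy]-3-(hydroxymethyl)-2-methylhepta-3,5-dienoate
Conditions: iBu2AlH, CH2Cl2, −78 °C
Reagents that add atoms: none
Why: Chemoselective DIBAL‑H reduction of the conjugated ethyl ester to the allylic alcohol; the hindered tert‑butyl ester is not attacked at −78 °C.

Step 16
Reactants: 24 tert-butyl (2R,3E,5Z)-6-bromo-7-[(tert-butyldimethylsilyl)oxy]-3-(hydroxymethyl)-2-methylhepta-3,5-dienoate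
Product: 25 tert-butyl (2R)-2-[(2R,3R)-3-{(Z)-2-bromo-3-[(tert-butyldimethylsilyl)oxy]prop-1-en-1-yl}-2-(hydroxymethyl)oxiran-2-yl]propanoate
Conditions: Ti(OiPr)4 (cat.), D-(−)-diethyl tartrate (cat.), t-BuOOH, 4 Å MS, CH2Cl2, −20 °C
Reagents that add atoms: tert-butyl hydroperoxide, CC(C)(C)OO
Why: Sharpless asymmetric epoxidation of the 2,3‑disubstituted (E)-allylic alcohol; the D‑tartrate should give the (2R,3R)-epoxy alcohol, which fixes C8 and, after inversion in step 17, C7, and only the allylic‑alcohol alkene reacts.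

Step 17
Reactants: 25 tert-butyl (2R)-2-[(2R,3R)-3-{(Z)-2-bromo-3-[(tert-butyldimethylsilyl)oxy]prop-1-en-1-yl}-2-(hydroxymethyl)oxiran-2-yl]propanoate
Product: 26 (3R,4R,5S)-5-{(Z)-2-bromo-3-[(tert-butyldimethylsilyl)oxy]prop-1-en-1-yl}-4-hydroxy-4-(hydroxymethyl)-3-methyloxolan-2-one
Conditions: BF3·OEt2 (cat.), CH2Cl2, −78 to −20 °C
Reagents that add atoms: none
Why: Acid‑catalysed epoxy‑ester lactonization: the tert‑butyl ester carbonyl opens the vinyl epoxide at its allylic carbon C7 with inversion (five is the only feasible ring size), C8 keeps its oxygen with retention, and isobutene is lost.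

Step 18
Reactants: 26 (3R,4R,5S)-5-{(Z)-2-bromo-3-[(tert-butyldimethylsilyl)oxy]prop-1-en-1-yl}-4-hydroxy-4-(hydroxymethyl)-3-methyloxolan-2-one
Product: 27 (2S,3S,4R)-2-{(Z)-2-bromo-3-[(tert-butyldimethylsilyl)oxy]prop-1-en-1-yl}-3-hydroxy-4-methyl-5-oxooxolane-3-carbaldehyde
Conditions: Dess–Martin periodinane, NaHCO3, CH2Cl2, 0 °C
Reagents that add atoms: none
Why: Dess–Martin oxidation of the primary alcohol gives the α‑hydroxy aldehyde (C9); the tertiary alcohol cannot be oxidized.

Step 19
Reactants: 27 (2S,3S,4R)-2-{(Z)-2-bromo-3-[(tert-butyldimethylsilyl)oxy]prop-1-en-1-yl}-3-hydroxy-4-methyl-5-oxooxolane-3-carbaldehyde; 13 (1E,5R,7S)-7-[(tert-butyldimethylsilyl)oxy]-5-hydroxy-1-iodo-2-methyl-6-methylidenenon-1-en-8-yn-3-one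
Product: 28 seco enyne precursor (C9–C10 joined; 8,9,14-triol; C5 vinyl bromide; C4 terminal alkyne)
Conditions: CrCl2, NiCl2 (cat.), chiral oxazoline sulfonamide ligand, Et3N, THF, rt
Reagents that add atoms: none
Why: Nozaki–Hiyama–Kishi coupling: zerovalent nickel inserts into the vinyl iodide much faster than into the hindered vinyl bromide, the alkenylchromium species adds with retention of the E geometry, and the chiral ligand on chromium should direct Re‑face attack to set the C9 carbinol.

Step 20
Reactants: 28 seco enyne precursor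
Product: 29 14-membered macrocyclic enyne triol
Conditions: Pd(PPh3)4 (cat.), CuI (cat.), iPr2NH, THF, rt, high dilution (slow addition)
Reagents that add atoms: none
Why: Intramolecular Sonogashira coupling joins C4 and C5 with retention of alkene geometry (C4 cis to C7); a 14‑membered ring can hold the linear enyne, and dilution suppresses oligomers.

Step 21
Reactants: 29 14-membered macrocyclic enyne triol
Product: 30 macrocyclic 9,14-diacetate
Conditions: Ac2O, pyridine, DMAP (cat.), CH2Cl2, 0 °C
Reagents that add atoms: acetic anhydride, CC(=O)OC(C)=O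
Why: Acetylation of the two secondary alcohols (the tertiary C8 alcohol is too hindered) installs the C9 acetate of the target and turns the C14 oxygen into the later leaving group.

Step 22
Reactants: 30 macrocyclic 9,14-diacetate
Product: 33 trans-fused bicyclic C12 ketone, via tertiary C1 radical 31 (not isolated), via C11 keto radical 32 (not isolated)
Conditions: Fe(acac)3 (cat.), PhSiH3, EtOH/ethylene glycol, 60 °C, high dilution
Reagents that add atoms: none
Why: Proposed new method: an iron hydride formed from Fe(acac)3 and PhSiH3 transfers a hydrogen atom to the unhindered CH2 terminus of the C1=C15 alkene, which turns C15 into the C1 methyl and gives tertiary radical 31; this adds across the ring to C10, the β‑carbon of the (E)-enone, to give α‑keto radical 32, which is reduced by divalent iron and protonated by ethanol (closest known reaction types: the intramolecular hydrogen‑atom‑transfer‑initiated radical conjugate addition of alkenes to enones, and tin‑ or titanocene‑mediated transannular radical cyclizations of macrocycles). The one new bond closes ring A in the 6‑endo‑trig mode and ring B in the 10‑exo‑trig mode, the 6‑endo course being enforced by polarity matching between the nucleophilic tertiary radical and the enone β‑carbon. C1 and C10 should be set through a chair‑like transition state with the C2–C9 bridge trans‑diequatorial and a Felkin–Anh arrangement at both flanking stereocenters (C2–OTBS and C9–OAc bonds anti to the forming bond, H2 and H9 in the π‑planes to avoid A(1,3) strain with C14 and the C11 methyl), which leads to the trans fusion of the target with the C1 methyl β and H10 α. C11 is set by kinetic protonation (or hydrogen‑atom transfer) from the α‑face, anti to the axial C1 methyl, which places the C11 methyl β. The step needs chemoselective hydrogen‑atom transfer to the C1=C15 alkene in the presence of the enone and the C5=C6 alkene; this is secured by the accessibility of the terminal CH2 and by carrying C3–C4 as an alkyne, so that no conjugated diene is present. The C14 acetate sits β to the new ketone so that the C13=C14 alkene can be unmasked after the radical event without making the C1 radical allylic.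

Step 23
Reactants: 33 trans-fused bicyclic C12 ketone
Product: 34 bicyclic (3Z,5E)-diene ketone
Conditions: Zn dust activated with Cu(OAc)2 and AgNO3, MeOH/H2O, 40 °C
Reagents that add atoms: none
Why: cis‑Semireduction of the conjugated enyne with activated zinc (Boland reduction) should give the 3Z alkene of the target; isolated alkenes, the ketone and the esters are inert.

Step 24
Reactants: 34 bicyclic (3Z,5E)-diene ketone
Product: 35 cyclohex-13-en-12-one
Conditions: DBU, CH2Cl2, 0 °C
Reagents that add atoms: none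
Why: E1cB elimination of the β‑acetoxy ketone gives the enone; deprotonation at C13 and irreversible loss of acetate should be much faster than enolization toward the hindered C11, which keeps its configuration.

Step 25
Reactants: 35 cyclohex-13-en-12-one
Product: 36 13α,14α-epoxy 12-ketone
Conditions: t-BuOOH, DBU (cat.), CH2Cl2, 0 °C
Reagents that add atoms: tert-butyl hydroperoxide, CC(C)(C)OO
Why: Weitz–Scheffer nucleophilic epoxidation: the hydroperoxide anion should attack C14 axially from the α‑face, anti to the axial C1 methyl, and the electron‑rich diene does not react with the nucleophilic oxidant.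

Step 26
Reactants: 36 13α,14α-epoxy 12-ketone
Product: 37 12β-alcohol
Conditions: NaBH4, CeCl3·7H2O, MeOH, −78 °C
Reagents that add atoms: none
Why: Luche reduction: hydride should attack C12 from the α‑face, anti to the axial C11 methyl and syn to the epoxide oxygen (the usual course for 2,3‑epoxy ketones under cerium chelation), giving the 12β‑alcohol trans to the epoxide.

Step 27
Reactants: 37 12β-alcohol
Product: 38 2,16-bis-O-TBS derivative of the target
Conditions: Ac2O, DMAP (cat.), pyridine, CH2Cl2, rt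
Reagents that add atoms: acetic anhydride, CC(=O)OC(C)=O
Why: Acetylation of the only free secondary alcohol (C12); the tertiary C8 alcohol is not acylated and C2 and C16 are silyl‑protected.

Step 28
Reactants: 38 2,16-bis-O-TBS derivative of the target
Product: 39 target
Conditions: HF·pyridine, pyridine, THF, 0 °C to rt
Reagents that add atoms: none
Why: Buffered fluoride desilylation removes both TBS ethers; the epoxide, the two acetates and the lactone should survive.

**Compound list**

1 | 2-methylenepropane-1,3-diol | C=C(CO)CO | starting material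
2 | 2-(hydroxymethyl)prop-2-en-1-yl acetate | CC(=O)OCC(=C)CO | intermediate
3 | 2-formylprop-2-en-1-yl acetate | CC(=O)OCC(=C)C=O | intermediate
4 | ethynyltrimethylsilane | C#C[Si](C)(C)C | starting material
5 | methyl[(trimethylsilyl)ethynyl]zinc | C[Zn]C#C[Si](C)(C)C | intermediate
6 | (3R)-3-hydroxy-2-methylidene-5-(trimethylsilyl)pent-4-yn-1-yl acetate | C[Si](C)(C)C#C[C@H](O)C(=C)COC(C)=O | intermediate
7 | (3R)-3-[(tert-butyldimethylsilyl)oxy]-2-methylidene-5-(trimethylsilyl)pent-4-yn-1-yl acetate | C[Si](C)(C)C#C[C@H](O[Si](C)(C)C(C)(C)C)C(=C)COC(C)=O | intermediate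
8 | (3S)-3-[(tert-butyldimethylsilyl)oxy]-2-methylidenepent-4-yn-1-ol | C#C[C@H](O[Si](C)(C)C(C)(C)C)C(=C)CO | intermediate
9 | (3S)-3-[(tert-butyldimethylsilyl)oxy]-2-methylidenepent-4-ynal | C#C[C@H](O[Si](C)(C)C(C)(C)C)C(=C)C=O | intermediate
10 | (E)-3-iodo-2-methylprop-2-enoic acid | OC(=O)/C(C)=C/I | starting material
11 | (E)-3-iodo-N-methoxy-N,2-dimethylprop-2-enamide | CON(C)C(=O)/C(C)=C/I | intermediate
12 | (E)-4-iodo-3-methylbut-3-en-2-one | CC(=O)/C(C)=C/I | intermediate
13 | (1E,5R,7S)-7-[(tert-butyldimethylsilyl)oxy]-5-hydroxy-1-iodo-2-methyl-6-methylidenenon-1-en-8-yn-3-one (C10–C14, C1–C4, C15, C20) | C#C[C@H](O[Si](C)(C)C(C)(C)C)C(=C)[C@H](O)CC(=O)/C(C)=C/I | intermediate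
14 | tert-butyl (R)-2-hydroxypropanoate | C[C@@H](O)C(=O)OC(C)(C)C | starting material
15 | tert-butyl (R)-2-{[(trifluoromethyl)sulfonyl]oxy}propanoate | C[C@@H](OS(=O)(=O)C(F)(F)F)C(=O)OC(C)(C)C | intermediate
16 | triethyl phosphonoacetate | CCOC(=O)CP(=O)(OCC)OCC | starting material
17 | sodium salt of triethyl phosphonoacetate | [Na+].CCOC(=O)[CH-]P(=O)(OCC)OCC | intermediate
18 | 4-tert-butyl 1-ethyl (3S)-2-(diethoxyphosphoryl)-3-methylbutanedioate (both epimers at the phosphonate carbon) | CCOC(=O)C([C@@H](C)C(=O)OC(C)(C)C)P(=O)(OCC)OCC | intermediate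
19 | 4-[(tert-butyldimethylsilyl)oxy]but-2-yn-1-ol | OCC#CCO[Si](C)(C)C(C)(C)C | starting material
20 | sodium cyclic alkoxy(vinyl)bis(2-methoxyethoxy)alanate from 19 | [Na+].COCCO[Al-]1(OCCOC)OCC=C1CO[Si](C)(C)C(C)(C)C | intermediate
21 | (Z)-3-bromo-4-[(tert-butyldimethylsilyl)oxy]but-2-en-1-ol | OC/C=C(\Br)CO[Si](C)(C)C(C)(C)C | intermediate
22 | (Z)-3-bromo-4-[(tert-butyldimethylsilyl)oxy]but-2-enal | O=C/C=C(\Br)CO[Si](C)(C)C(C)(C)C | intermediate
23 | 4-tert-butyl 1-ethyl (2E,3R)-2-{(2Z)-3-bromo-4-[(tert-butyldimethylsilyl)oxy]but-2-en-1-ylidene}-3-methylbutanedioate | CCOC(=O)/C(=C/C=C(\Br)CO[Si](C)(C)C(C)(C)C)[C@@H](C)C(=O)OC(C)(C)C | intermediate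
24 | tert-butyl (2R,3E,5Z)-6-bromo-7-[(tert-butyldimethylsilyl)oxy]-3-(hydroxymethyl)-2-methylhepta-3,5-dienoate | OC/C(=C/C=C(\Br)CO[Si](C)(C)C(C)(C)C)[C@@H](C)C(=O)OC(C)(C)C | intermediate
25 | tert-butyl (2R)-2-[(2R,3R)-3-{(Z)-2-bromo-3-[(tert-butyldimethylsilyl)oxy]prop-1-en-1-yl}-2-(hydroxymethyl)oxiran-2-yl]propanoate | OC[C@]1(O[C@@H]1/C=C(\Br)CO[Si](C)(C)C(C)(C)C)[C@@H](C)C(=O)OC(C)(C)C | intermediate
26 | (3R,4R,5S)-5-{(Z)-2-bromo-3-[(tert-butyldimethylsilyl)oxy]prop-1-en-1-yl}-4-hydroxy-4-(hydroxymethyl)-3-methyloxolan-2-one | OC[C@@]1(O)[C@H](/C=C(\Br)CO[Si](C)(C)C(C)(C)C)OC(=O)[C@@H]1C | intermediate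
27 | (2S,3S,4R)-2-{(Z)-2-bromo-3-[(tert-butyldimethylsilyl)oxy]prop-1-en-1-yl}-3-hydroxy-4-methyl-5-oxooxolane-3-carbaldehyde | O=C[C@@]1(O)[C@H](/C=C(\Br)CO[Si](C)(C)C(C)(C)C)OC(=O)[C@@H]1C | intermediate
28 | seco enyne precursor: lactone (C19 to O7) carrying the C5 vinyl bromide and, through the (9R)-carbinol, the (10E)-enone chain with 14-OH, C1=C15 methylene, 2-OTBS and the terminal C3–C4 alkyne | C#C[C@H](O[Si](C)(C)C(C)(C)C)C(=C)[C@H](O)CC(=O)/C(C)=C/[C@@H](O)[C@@]1(O)[C@H](/C=C(\Br)CO[Si](C)(C)C(C)(C)C)OC(=O)[C@@H]1C | intermediate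
29 | 14-membered carbocyclic (5E,10E)-dien-3-yne: 8,9,14-triol, 12-ketone, C1=C15 methylene, 2,16-bis-TBS ether, γ-lactone C19 to O7 | O=C1/C(C)=C/[C@@H](O)[C@@]2(O)[C@H](/C=C(CO[Si](C)(C)C(C)(C)C)\C#C[C@H](O[Si](C)(C)C(C)(C)C)C(=C)[C@H](O)C1)OC(=O)[C@@H]2C | intermediate
30 | 9,14-diacetate of 29 (key-step substrate) | O=C1/C(C)=C/[C@@H](OC(C)=O)[C@@]2(O)[C@H](/C=C(CO[Si](C)(C)C(C)(C)C)\C#C[C@H](O[Si](C)(C)C(C)(C)C)C(=C)[C@H](OC(C)=O)C1)OC(=O)[C@@H]2C | intermediate
31 | tertiary C1 radical of the macrocycle (C15 now methyl) | O=C1/C(C)=C/[C@@H](OC(C)=O)[C@@]2(O)[C@H](/C=C(CO[Si](C)(C)C(C)(C)C)\C#C[C@H](O[Si](C)(C)C(C)(C)C)[C](C)[C@H](OC(C)=O)C1)OC(=O)[C@@H]2C | intermediate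
32 | bicyclic C11 α-keto radical after C1–C10 bond formation | O=C1[C](C)[C@@H]2[C@@H](OC(C)=O)[C@@]3(O)[C@H](/C=C(CO[Si](C)(C)C(C)(C)C)\C#C[C@H](O[Si](C)(C)C(C)(C)C)[C@@]2(C)[C@H](OC(C)=O)C1)OC(=O)[C@@H]3C | intermediate
33 | trans-fused bicyclic 12-ketone: ring A cyclohexanone with 14β-OAc and 11β-methyl, ring B cyclodec-5-en-3-yne, 9-OAc, 8-OH, 2,16-bis-TBS ether, γ-lactone; C1, C2, C7–C11, C17 configured as in 39 | O=C1[C@H](C)[C@@H]2[C@@H](OC(C)=O)[C@@]3(O)[C@H](/C=C(CO[Si](C)(C)C(C)(C)C)\C#C[C@H](O[Si](C)(C)C(C)(C)C)[C@@]2(C)[C@H](OC(C)=O)C1)OC(=O)[C@@H]3C | intermediate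
34 | (3Z,5E)-diene analogue of 33 | O=C1[C@H](C)[C@@H]2[C@@H](OC(C)=O)[C@@]3(O)[C@H](/C=C(CO[Si](C)(C)C(C)(C)C)\C=C/[C@H](O[Si](C)(C)C(C)(C)C)[C@@]2(C)[C@H](OC(C)=O)C1)OC(=O)[C@@H]3C | intermediate
35 | cyclohex-13-en-12-one (9-OAc, 8-OH, 2,16-bis-TBS ether) | O=C1[C@H](C)[C@@H]2[C@@H](OC(C)=O)[C@@]3(O)[C@H](/C=C(CO[Si](C)(C)C(C)(C)C)\C=C/[C@H](O[Si](C)(C)C(C)(C)C)[C@@]2(C)C=C1)OC(=O)[C@@H]3C | intermediate
36 | 13α,14α-epoxy 12-ketone | O=C1[C@H](C)[C@@H]2[C@@H](OC(C)=O)[C@@]3(O)[C@H](/C=C(CO[Si](C)(C)C(C)(C)C)\C=C/[C@H](O[Si](C)(C)C(C)(C)C)[C@@]2(C)[C@H]2O[C@@H]12)OC(=O)[C@@H]3C | intermediate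
37 | 13α,14α-epoxy 12β-alcohol | O[C@@H]1[C@H](C)[C@@H]2[C@@H](OC(C)=O)[C@@]3(O)[C@H](/C=C(CO[Si](C)(C)C(C)(C)C)\C=C/[C@H](O[Si](C)(C)C(C)(C)C)[C@@]2(C)[C@H]2O[C@@H]12)OC(=O)[C@@H]3C | intermediate
38 | 2,16-bis-O-(tert-butyldimethylsilyl) derivative of the target | CC(=O)O[C@@H]1[C@H](C)[C@@H]2[C@@H](OC(C)=O)[C@@]3(O)[C@H](/C=C(CO[Si](C)(C)C(C)(C)C)\C=C/[C@H](O[Si](C)(C)C(C)(C)C)[C@@]2(C)[C@H]2O[C@@H]12)OC(=O)[C@@H]3C | intermediate
39 | target | CC(=O)O[C@@H]1[C@H](C)[C@@H]2[C@@H](OC(C)=O)[C@@]3(O)[C@H](/C=C(CO)\C=C/[C@H](O)[C@@]2(C)[C@H]2O[C@@H]12)OC(=O)[C@@H]3C | target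

**Step count and risks**

Total step count: 28. Longest linear sequence: 17 steps (steps 10, 11, 14–28; the branch through steps 1–6 and 9 is equally long).

Steps most likely to fail:

1. Step 22 (Proposed new method). The hydrogen atom may be transferred to the enone or the enyne alkene instead of the C1=C15 alkene, the C1 radical may be reduced before it cyclizes, or the ring closure may pass through a transition state that gives the cis‑fused or C1/C10‑epimeric bicycle. The fallback uses known radical chemistry, sets out from 29 and comes back at 33. Hydroxyl‑directed epoxidation of the C1=C15 alkene (VO(acac)2, t-BuOOH; directed by the C14 alcohol) would give spiro-epoxide triol F1, and acetylation (Ac2O, pyridine) would give epoxy diacetate F2. Cp2TiCl (from Cp2TiCl2 and Zn dust; Nugent–RajanBabu conditions) opens the epoxide homolytically to a tertiary C1 radical that undergoes the same transannular conjugate addition, a titanocene‑mediated cyclization type known for macrocyclic epoxides, to give C15-hydroxy bicyclic ketone F3. Its primary alcohol is converted with 1,1'-thiocarbonyldiimidazole into imidazole-1-carbothioate F4, and Barton–McCombie deoxygenation ((Me3Si)3SiH, AIBN) returns 33.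

2. Step 20. Oligomerization may outrun ring closure, reductive elimination may stall in the strained palladacycle, or the free C9 alcohol may translactonize under the amine. The fallback closes the ring by a Nozaki–Hiyama–Kishi reaction instead, sets out from 26 and 9 and comes back at 29. Intermolecular Sonogashira coupling of 26 with 9 (Pd(PPh3)4, CuI, iPr2NH) would give enyne enal diol F5. The aldol of step 9 with 12 would then give iodoenone triol F6, and selective oxidation of the primary alcohol (TEMPO, PhI(OAc)2) would give iodoenone aldehyde F7. Intramolecular coupling (CrCl2, NiCl2 cat., chiral sulfonamide ligand, high dilution) forms the C9–C10 bond and the 14‑membered ring of 29.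

3. Step 25. Base may epimerize the kinetically set axial C11 methyl while C12 is a ketone, or the peroxide may attack the β‑face. The fallback removes the ketone first and epoxidizes electrophilically while ring B still holds the deactivated enyne; it sets out from 33 and comes back at 38. DBU elimination on 33 would give enynyl cyclohexenone F8, immediate Luche reduction would give 12β-allylic alcohol F9, and acetylation would give allylic acetate F10. mCPBA (NaHCO3 buffer) should attack the C13=C14 alkene from the α‑face, anti to the 12β‑acetate and the C1 methyl, to give alkynyl epoxide F11, and activated zinc semireduction returns 38.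

**Further compounds**

F1 | step 22 | spiro-epoxide triol (C1–C15 epoxide of 29, either configuration at C1) | O=C1/C(C)=C/[C@@H](O)[C@@]2(O)[C@H](/C=C(CO[Si](C)(C)C(C)(C)C)\C#C[C@H](O[Si](C)(C)C(C)(C)C)C3(CO3)[C@H](O)C1)OC(=O)[C@@H]2C
F2 | step 22 | epoxy diacetate (9,14-diacetate of F1) | O=C1/C(C)=C/[C@@H](OC(C)=O)[C@@]2(O)[C@H](/C=C(CO[Si](C)(C)C(C)(C)C)\C#C[C@H](O[Si](C)(C)C(C)(C)C)C3(CO3)[C@H](OC(C)=O)C1)OC(=O)[C@@H]2C
F3 | step 22 | C15-hydroxy bicyclic ketone (33 with CH2OH in place of the C1 methyl) | O=C1[C@H](C)[C@@H]2[C@@H](OC(C)=O)[C@@]3(O)[C@H](/C=C(CO[Si](C)(C)C(C)(C)C)\C#C[C@H](O[Si](C)(C)C(C)(C)C)[C@@]2(CO)[C@H](OC(C)=O)C1)OC(=O)[C@@H]3C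
F4 | step 22 | imidazole-1-carbothioate of F3 | O=C1[C@H](C)[C@@H]2[C@@H](OC(C)=O)[C@@]3(O)[C@H](/C=C(CO[Si](C)(C)C(C)(C)C)\C#C[C@H](O[Si](C)(C)C(C)(C)C)[C@@]2(COC(=S)n4ccnc4)[C@H](OC(C)=O)C1)OC(=O)[C@@H]3C
F5 | step 20 | enyne enal diol (26 coupled to 9 at C4–C5) | OC[C@@]1(O)[C@H](/C=C(CO[Si](C)(C)C(C)(C)C)\C#C[C@H](O[Si](C)(C)C(C)(C)C)C(=C)C=O)OC(=O)[C@@H]1C
F6 | step 20 | iodoenone triol (aldol adduct of F5 with 12) | OC[C@@]1(O)[C@H](/C=C(CO[Si](C)(C)C(C)(C)C)\C#C[C@H](O[Si](C)(C)C(C)(C)C)C(=C)[C@H](O)CC(=O)/C(C)=C/I)OC(=O)[C@@H]1C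
F7 | step 20 | iodoenone aldehyde (C9 aldehyde of F6) | O=C[C@@]1(O)[C@H](/C=C(CO[Si](C)(C)C(C)(C)C)\C#C[C@H](O[Si](C)(C)C(C)(C)C)C(=C)[C@H](O)CC(=O)/C(C)=C/I)OC(=O)[C@@H]1C
F8 | step 25 | enynyl cyclohexenone (35 with the C3–C4 alkyne) | O=C1[C@H](C)[C@@H]2[C@@H](OC(C)=O)[C@@]3(O)[C@H](/C=C(CO[Si](C)(C)C(C)(C)C)\C#C[C@H](O[Si](C)(C)C(C)(C)C)[C@@]2(C)C=C1)OC(=O)[C@@H]3C
F9 | step 25 | 12β-allylic alcohol | O[C@@H]1[C@H](C)[C@@H]2[C@@H](OC(C)=O)[C@@]3(O)[C@H](/C=C(CO[Si](C)(C)C(C)(C)C)\C#C[C@H](O[Si](C)(C)C(C)(C)C)[C@@]2(C)C=C1)OC(=O)[C@@H]3C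
F10 | step 25 | 12β-allylic acetate | CC(=O)O[C@@H]1[C@H](C)[C@@H]2[C@@H](OC(C)=O)[C@@]3(O)[C@H](/C=C(CO[Si](C)(C)C(C)(C)C)\C#C[C@H](O[Si](C)(C)C(C)(C)C)[C@@]2(C)C=C1)OC(=O)[C@@H]3C
F11 | step 25 | alkynyl 13α,14α-epoxide (38 with the C3–C4 alkyne) | CC(=O)O[C@@H]1[C@H](C)[C@@H]2[C@@H](OC(C)=O)[C@@]3(O)[C@H](/C=C(CO[Si](C)(C)C(C)(C)C)\C#C[C@H](O[Si](C)(C)C(C)(C)C)[C@@]2(C)[C@H]2O[C@@H]12)OC(=O)[C@@H]3C
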